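The data were generated by integration with made-up constants; the scatter is artificial.

The autumn run, a closed stirred flask with the recipe now in question, held 26.1% single product, 3.7% double product and 7.7% isomer at 5.00 min. I wanted the share of single product in these three, the selectivity, in each set-up.

| flask | substrate | reagent | remark | time |
|---|---|---|---|---|
| autumn | 0.15 M | 1.5 equiv | run made earlier |  |
| dusk | 0.15 M | 3 equiv | run made earlier |  |
| blue | 0.15 M | 1.50 equiv | one stirred flow tank at steady state, fed with the mixture as stated, mean residence time 8.0 min |  |
| teal | 0.15 M | 1.50 equiv | plug flow through a tube for 8.0 min, no back-mixing | 8.0 min |
| violet | 0.15 M | 1.50 equiv | a closed flask charged with all of it at once and left for 8.0 min | 8.0 min |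
| green | 0.15 M (fed, over 8.00 min) | 1.50 equiv | all but substrate at the start; substrate goes in evenly over 8.00 min, the run ends at 8.0 min | 8.0 min |

autumn run (percent of the substrate charged)

| time / min | single product / % | double product / % | isomer of the product / % |
|---|---|---|---|
| 0.250 | 2.8 | 0 | 0.6 |
| 0.667 | 6.6 | 0 | 0.8 |
| 1.33 | 12.4 | 0.4 | 1.0 |
| 2.00 | 16.4 | 0.3 | 1.4 |
| 3.00 | 20.7 | 1.6 | 3.4 |
| 4.00 | 23.9 | 2.1 | 5.7 |
| 5.00 | 26.1 | 3.7 | 7.7 |

dusk run (percent of the substrate charged)

| time / s | single product / % | double product / % | isomer of the product / % |
|---|---|---|---|
| 10.0 | 2.9 | 0 | 0 |
| 15.0 | 5.3 | 0 | 0 |
| 20.0 | 6.8 | 0.2 | 0.8 |
| 30.0 | 10.0 | 0 | 0.4 |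
| 40.0 | 12.1 | 0.7 | 0.8 |
| 50.0 | 14.6 | 0.4 | 0.7 |

(scatter of a reading: 0.3 percentage points)

- the stated concentrations are those of everything mixed, before any reaction; amounts are the same in each set-up
- what was read earlier has a scatter of 0.3 percentage points, one standard deviation
- steps thought possible: substrate + reagent -> single product + by-product; reagent + single product -> double product + by-product; single product <-> isomer of the product
- the feed brings no volume worth counting
- the earlier runs were made in a closed, stirred flask

1. the set-up with the highest share of single product in all that became single product or double product or isomer of the product, at the outlet or at the end ("none" if the first two lie within 2 percentage points) (blue / teal / violet / green / none)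
2. share of single product in all that became single product or double product or isomer of the product, at the outlet or at the end, blue
3. share of single product in all that became single product or double product or isomer of the product, at the outlet or at the end, teal
4. share of single product in all that became single product or double product or isomer of the product, at the outlet or at the end, violet
5. share of single product in all that became single product or double product or isomer of the product, at the outlet or at the end, green

Over that run the mean of the curve of c(single) was 16.8%. So I defined the drain λ, the pseudo-first-order loss of single product, as double product plus isomer formed per unit of mean single product and per minute: 0.136 min⁻¹. With h, the time integral of c(single) over its final value, the share is one over one plus λh.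

Then I turned the settings by hand. For the closed flask, violet, a straight rise would give h as 0.5 of the time and a share of 64.8%. But the autumn curve bends: up to 5.00 min its mean was 0.644 of its end value. That run ends earlier than violet does, so I carried both this ratio and λ over to 8.0 min as assumptions, not readings, and estimated h at 5.16 min and the share at 58.9%. Teal's tube ages each slice like that flask, so it gets the same. The tank, blue, holds its outlet state for the full residence time, so h is 8.00 min and the share 48.0%. Green's feed makes product on a rising ramp, a third of the time before the same assumed bend, so I estimated h at 3.44 min and the share at 68.2%.

The forecast named green, with 51% for blue, 57% for teal, 57% for violet and 70% for green: “Semi-batch feed gives younger product on average”. My numbers differ slightly from these.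

The flasks gave 56.0% for blue, 58.8% for teal, 58.8% for violet and 69.0% for green, so green led.

    substrate + reagent → single product + by-product (k = 0.00827 M⁻¹ s⁻¹)
    reagent + single product → double product + by-product (k = 0.00395 M⁻¹ s⁻¹)
    single product ⇌ isomer of the product (K = 1.00, k = 0.00197 s⁻¹)

Blue parted from my reckoning: its share implies a drain of 0.0982 min⁻¹ over its h, lower than the autumn value. For green's neighbour at 0.60 M, with equivalents and time held, I multiplied the double-product part of λ by 4.00, since that step takes reagent, and kept the isomer part. That gave 0.268 min⁻¹ and, with green's h, a share of 52.0%. The neighbour gave 51.4%, with double product at 18.2% of the substrate charged.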